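The charge of X in autumn is small, 33.0 mM, less than the 44.0 mM of L and E together, and in each flask L and E compete for X.

| flask | L | E | X | time |
|---|---|---|---|---|
| autumn | 22 mM | 22.0 mM | 33.0 mM | 25 s |
| dawn | 22 mM | 22.0 mM | 66.0 mM | 25 s |

    X + E → X.E (k1 = 1.6 M⁻¹ s⁻¹)
    L.X + X.E → Q (k2 = 3.2 M⁻¹ s⁻¹)
    L + X → L.X (k3 = 0.59 M⁻¹ s⁻¹)

- which of these there is most of at the end, counted by the L in it, autumn (Q / L.X / L)
- which of these there is most of at the end, counted by the L in it, dawn (Q / L.X / L)
- amount of the one of these that there is most of at the end, in percent of the L charged, autumn
- amount of the one of these that there is most of at the end, in percent of the L charged, dawn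

Two extremes can be done in the head. If c_X stayed at its charge, L would decay pseudo-first-order, and the fraction left would be exp(−k·c_X·t), with k the constant of L + X: 61.5 % in autumn and 37.8 % at dawn. If E instead took its full charge of X at once, c_X would stand at 11.0 mM in autumn and 44.0 mM at dawn, which leaves 85.0 % and 52.3 % of L. The real flasks start at the first extreme and slide towards the second, since X goes to E faster than to L at the start. We commit to the middle, c_X at its charge less half of c_E's charge, and get 72.3 % of L in autumn and 44.4 % at dawn. L leads in both, we bet, since at dawn the remainder must be shared between L.X and Q.

There is a firmer tie. Divide the rate of loss of L by that of E: c_X and time drop out, and the fraction of L left equals the fraction of E left raised to the power s, the ratio of the two constants, the selectivity factor 0.369.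

The forecast says L in autumn with 73 % (70 % to 76 %) and L at dawn with 50.5 % (47 % to 54 %), on the grounds that “E takes most of the X much faster”. Its dawn figure stands above ours.

The simulation gives L in autumn at 72.9 % and L at dawn at 50.3 %, inside the forecast's ranges, and our dawn figure lies below it. At dawn 15.5 % of the E charge remained at the end, and raised to s that gives 50.3 % of L.

Read the dawn flask at 1.0 min instead: 2.65 % of E is left, and s gives 26.2 % of L. The computed flask holds 26.2 % of L, and there Q leads with 53.6 %, so a later reading is what turns the forecast's answer wrong.

The constants are assumed; the run is a simulation.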